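The earlier runs and the new flask were computed from invented constants.

The flasks end at 5.0 h, later than Wednesday's last reading at 60.0 min, so I did not stretch the percent made forward but worked with the fraction of substrate left, assuming first order in reagent and one reagent spent per target.

common to all: catalyst 0.61 mM

|  | substrate | reagent | remark | time |
|---|---|---|---|---|
| Wednesday's | 0.25 M | 1.2 M | run made earlier |  |
| grey | 0.25 M | 0.793 M |  | 5.0 h |
| blue | 0.40 M | 0.793 M |  | 5.0 h |
| violet | 0.60 M | 0.793 M |  | 5.0 h |

Wednesday's run (percent of the substrate charged)

| time / min | target / % | substrate / % |
|---|---|---|
| 5.00 | 0 | 99 |
| 10.0 | 3 | 98 |
| 15.0 | 4 | 95 |
| 30.0 | 9 | 91 |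
| 60.0 | 15 | 83 |

(standard deviation of a reading: 1.5 percentage points)

- the numbers in the tables scatter with a standard deviation of 1.5 percentage points
- a reading or a percentage of target counts all its forms, free or not
- "hardly changes" means that all values lie within two and a half points (for a concentration: within two and a half percent of the largest)

- amount of target at the end, in percent of the substrate charged for grey, blue, violet, in this order
- the course of these numbers from the first flask to the last (falls all the way / hardly changes / rises, then falls / rises all the way / falls, then rises)

Wednesday's 83 % of substrate at 60.0 min, under 1.2 M of reagent, gave me my clearing constant, the logarithm of the inverse fraction left per molar hour of reagent: 0.155 /M/h. It is a reading with its scatter, and multiplied by a reagent concentration it becomes the pseudo-first-order constant.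

For the bound from above I held the reagent at its charge of 0.793 M, which gave 46.0 % made at any of the three loadings. For the bound from below I held the reagent throughout at the level left after that much target, which gave 33.1 % in violet and 40.9 % in grey. I then fed each bound into the other, taking the upper one at the midpoint of the reagent spent. That narrowed grey to at most 43.8 % and at least 41.2 %, and violet to at most 41.6 % and at least 34.4 %. Violet's upper bound still stood above grey's lower one, so my brackets leaned towards a fall without proving it.

The forecast gave 43 %, 39 % and 35 %, a course that falls all the way, in its words “I therefore expect a modest fall, shading the higher loadings down”. Its grey value stood inside my grey bracket, and its violet value stood inside my violet bracket, near the lower edge.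

The flasks gave 42.5 %, 39.5 % and 35.9 %, a course that falls all the way.

    reagent + target ⇌ idle adduct, settled at all times (K = 31.0 /M)
    substrate + reagent + catalyst ⇌ target + catalyst, rate k2*[substrate]*[reagent]*[catalyst] forward; the back reaction follows from the equilibrium constant (K = 5.80 /M, k = 270 /M²/h)

In violet the reagent ended at 48 % of its charge, with 33.1 % of the substrate charged standing as idle adduct, counted in the target. Dividing the logarithm of violet's inverse fraction left, 64.1 %, by my constant and the time gave a mean reagent of 0.574 M, against 0.381 M at its end. The same division for grey gave 0.712 M, against 0.586 M at its end.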